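**Plan**
Numbering: ring C1 (quaternary; CH3 and chain C12–C23), C2 (CH carrying C9–C11), C3 (=C7(CH3)–C8HO), C4, C5, C6 (C(OH)CH3).
Retrosynthetic cuts, in order: C16=C17 (phosphonate olefination, geranyl unit C17–C23), C14=C15 (Wittig), C3=C7 (olefination, C8 kept as a nitrile), C2–C9 (enolate allylation), ring bond C2–C3 (metathesis), and last C1–C6 (allylboration), leaving nerol and methyl levulinate.
Enabling feature: C1 and C6 are adjacent fully substituted carbons; C6 with its methyl and C5–C4–C3 is the ketone carbon of a levulinate, and C1 with its methyl, C2 and C12–C14 is the γ-carbon of a neryl unit, so one allylboration joins them.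
Forward: the C1–C6 bond and a temporary γ-lactone come first; O6 is then moved from the lactone into a six-membered methyl acetal with C14; the cyclohexane closes at C2–C3; C9–C11, C7/C8, C15/C16 and C17–C23 follow in that order.
Stereochemistry: C1 and C6 from the Z alkene and the chiral diol in a chair transition state; C2 by equilibration to the equatorial position of the rigid trans-fused bicyclic acetal; the Z enal from allylic strain (cyano beside C2); the E alkenes from stabilised ylide and phosphonate olefinations and from geranyl bromide.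

Key step: step 2

Assumption: the (R)-diol is taken to open the ketone face that gives (S)-C6; should the sense prove opposite, the commercial (S)-diol is used and nothing else changes.

**Step 1**
Reactants: 1 nerol
Product: 2 nerylboronic acid
Conditions: B2(OH)4 (1.2 equiv), Pd(MeCN)4(BF4)2 (1 mol%), DMSO/MeOH, 25 °C, argon; used as a stock solution
Reagents that add atoms: tetrahydroxydiboron, OB(O)B(O)O
Why: Allylic C–OH borylation catalysed by divalent palladium proceeds through an η3-allyl intermediate to the linear allylboronic acid under conditions mild enough to keep the Z trisubstituted alkene.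

**Step 2**
Reactants: 2 nerylboronic acid; 3 methyl levulinate
Product: 5 (5S)-5-[(3S)-3,7-dimethylocta-1,6-dien-3-yl]-5-methyloxolan-2-one, via O-boryl hydroxy ester 4 (not isolated)
Conditions: (R)-3,3'-dibromo-1,1'-bi-2-naphthol (20 mol%), t-BuOH (3 equiv), molecular sieves (3 Å), toluene, 25 °C; then dilute aq. HCl, 25 °C
Reagents that add atoms: none
Why: The boronic acid, activated as its mixed ester with the chiral diol, binds the ketone oxygen and transfers the allyl unit through a closed six-membered chair in which the γ-carbon (C1) bonds to the carbonyl carbon (C6) with allylic transposition, so that the boron-bearing CH2 and its neighbour become the vinyl group. The closest known reaction type is the diol-catalysed allylboration of ketones with γ,γ-disubstituted allylboronic acids, which gives adjacent quaternary and tertiary carbinol carbons. The relative configuration of C1 and C6 follows from the Z geometry (homoprenyl chain axial, C1 methyl equatorial) together with the ketone methyl axial and the longer ester arm equatorial, and the absolute configuration from the ketone face left open by the 3,3'-dibromo groups of the diol. The tertiary borate oxygen then attacks the ester carbonyl (C3) in a 5-exo-trig acyl substitution that closes the γ-lactone and expels methanol, completed by the acid wash. The step needs γ- over α-attack, ketone over ester chemoselectivity and discrimination between the two ketone substituents; the cyclic transition state secures the first, the inertness of esters toward allylboron reagents the second, and the size difference between methyl and the CH2CH2CO2Me arm, amplified by the bulky diol on boron, the third.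

**Step 3**
Reactants: 5 lactone
Product: 7 (4S)-4-methyl-4-[(2S)-2-methyl-5-oxooxolan-2-yl]hex-5-enal, via epoxide 6 (not isolated)
Conditions: mCPBA (1.05 equiv), CH2Cl2, 0 °C; then H5IO6 (1.3 equiv), THF/H2O, 0 → 25 °C
Reagents that add atoms: 3-chloroperoxybenzoic acid, O=C(OO)c1cccc(Cl)c1
Why: Prilezhaev epoxidation selects the electron-rich trisubstituted alkene over the hindered vinyl group, and periodic acid then hydrolyses the epoxide and cleaves the glycol (Malaprade cleavage) to the C14 aldehyde without touching the lactone.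

**Step 4**
Reactants: 7 aldehyde lactone
Product: 8 (5S)-5-[(3S)-6,6-dimethoxy-3-methylhex-1-en-3-yl]-5-methyloxolan-2-one
Conditions: HC(OMe)3, MeOH, PPTS (cat.), 25 °C
Reagents that add atoms: trimethyl orthoformate, COC(OC)OC; methanol, CO
Why: Acid-catalysed acetalisation with the orthoformate as water scavenger masks the aldehyde against the organolithium of the next step, the tertiary γ-lactone being stable to these conditions.

**Step 5**
Reactants: 8 lactone acetal
Product: 10 4-[(2S,3S)-3-ethenyl-6-methoxy-2,3-dimethyloxan-2-yl]butan-2-one (both anomers at the acetal carbon), via hydroxy ketone 9 (not isolated)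
Conditions: MeLi (1.1 equiv), THF, −78 °C; AcOH quench; then PPTS (cat.), molecular sieves (4 Å), CH2Cl2, 25 °C
Reagents that add atoms: methyllithium, [Li]C
Why: Single addition of methyllithium to the γ-lactone stops at the tetrahedral lithium alkoxide at low temperature and gives the methyl ketone on quench, after which acid-catalysed transacetalisation lets the freed tertiary hydroxyl displace one methoxy group in a 6-exo closure, so that O6 and C14 are protected in one ring whose acetal carbon is a transient stereocentre carried as a mixture.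

**Step 6**
Reactants: 10 methyl ketone
Product: 11 triethyl({4-[(2S,3S)-3-ethenyl-6-methoxy-2,3-dimethyloxan-2-yl]but-1-en-2-yl}oxy)silane
Conditions: Et3SiCl, LiN(i-Pr)2, THF, −78 °C (base added to ketone and silyl chloride); Et3N-buffered work-up
Reagents that add atoms: chlorotriethylsilane, CC[Si](Cl)(CC)CC
Why: Kinetic enolisation of the methyl ketone at the methyl group with in situ silyl trapping gives the less substituted silyl enol ether (C3=CH2).

**Step 7**
Reactants: 11 silyl enol ether
Product: 12 triethyl{[(4aS,8aS)-2-methoxy-4a,8a-dimethyl-3,4,4a,7,8,8a-hexahydro-2H-chromen-6-yl]oxy}silane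
Conditions: (H2IMes)(PCy3)Cl2Ru=CHPh (second-generation Grubbs catalyst, 10 mol%), toluene (high dilution), 80 °C, argon purge
Reagents that add atoms: none
Why: Ring-closing metathesis of the silyl enol ether with the C1 vinyl group forms the six-membered C2=C3 enol ether with loss of ethylene, the two arms being held gauche on the oxane ring; no stereocentre is created and the trans ring fusion follows from C1 and C6.

**Step 8**
Reactants: 12 cyclic silyl enol ether; 13 allyl methyl carbonate
Product: 15 (4aS,5S,8aS)-2-methoxy-4a,8a-dimethyl-5-(prop-2-en-1-yl)octahydro-6H-chromen-6-one, via C2-epimeric allyl ketones 14 (not isolated)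
Conditions: Pd2(dba)3 (2.5 mol%), Ph2PCH2CH2PPh2 (6 mol%), Bu4N[Ph3SiF2] (0.35 equiv), THF, 25 °C; then NaOMe (0.3 equiv), MeOH, 25 °C
Reagents that add atoms: none
Why: Tsuji–Trost allylation of the silyl enol ether (the enolate released at C2 attacks the η3-allyl complex formed from zerovalent palladium) is regiospecific for C2, and the new C2 centre is then set by methoxide equilibration to the equatorial epimer, because an axial allyl group would be syn-diaxial to the C6 methyl in the rigid trans-fused bicycle.

**Step 9**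
Reactants: 15 allyl ketone; 16 diethyl (1-cyanoethyl)phosphonate
Product: 17 (2Z)-2-[(4aS,5R,8aS)-2-methoxy-4a,8a-dimethyl-5-(prop-2-en-1-yl)octahydro-6H-chromen-6-ylidene]propanenitrile
Conditions: NaH (2.8 equiv), 16 (3.0 equiv), THF, 0 → 65 °C
Reagents that add atoms: none
Why: Horner–Wadsworth–Emmons olefination with the small cyano-stabilised phosphonate anion converts the hindered C3 ketone into the tetrasubstituted unsaturated nitrile, the Z isomer being favoured because the slim cyano group rather than the methyl group comes to lie beside the equatorial C2 substituent (allylic 1,3-strain), while the weakly basic anion, kept in slight excess over NaH, should not deconjugate the product.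

**Step 10**
Reactants: 17 allyl nitrile
Product: 19 (2Z)-2-[(4aS,5R,8aS)-5-(3-hydroxypropyl)-2-methoxy-4a,8a-dimethyloctahydro-6H-chromen-6-ylidene]propanenitrile, via B-alkyl-9-BBN adduct 18 (not isolated)
Conditions: 9-borabicyclo[3.3.1]nonane (1.5 equiv), THF, 0 → 25 °C; then NaBO3·4H2O, THF/H2O, 25 °C
Reagents that add atoms: sodium perborate (oxygen), [Na+].[Na+].O[B-]1(O)OO[B-](O)(O)OO1
Why: Anti-Markovnikov hydroboration with the bulky borane selects the monosubstituted alkene over the tetrasubstituted electron-poor alkene and the nitrile, and perborate oxidises the borane to the C11 alcohol under conditions too mild to hydrate the nitrile.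

**Step 11**
Reactants: 19 hydroxy acetal
Product: 20 (2Z)-2-[(4aS,5R,8aS)-2-hydroxy-5-(3-hydroxypropyl)-4a,8a-dimethyloctahydro-6H-chromen-6-ylidene]propanenitrile (lactol, both anomers)
Conditions: AcOH/THF/H2O (3:1:1), 40 °C
Reagents that add atoms: water, O
Why: Mild aqueous acid hydrolysis of the mixed methyl acetal releases the lactol, the masked C14 aldehyde, while nitrile and alkene are inert.

**Step 12**
Reactants: 20 lactol; 21 2-(triphenyl-λ5-phosphanylidene)propanal
Product: 22 (2Z)-2-{(2R,3S,4S)-4-hydroxy-2-(3-hydroxypropyl)-3,4-dimethyl-3-[(3E)-4-methyl-5-oxopent-3-en-1-yl]cyclohexylidene}propanenitrile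
Conditions: 21 (2 equiv), toluene, 90 °C
Reagents that add atoms: none
Why: Wittig olefination of the lactol through its open hydroxy aldehyde with the stabilised formyl ylide gives the (E)-2-methyl enal (E selectivity of stabilised ylides), the α-methyl group and the hindered tertiary hydroxyl disfavouring oxa-Michael reclosure.

**Step 13**
Reactants: 23 geranyl bromide
Product: 24 diethyl [(2E)-3,7-dimethylocta-2,6-dien-1-yl]phosphonate
Conditions: P(OEt)3, neat, 130 °C
Reagents that add atoms: triethyl phosphite, CCOP(OCC)OCC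
Why: The Michaelis–Arbuzov reaction of the primary allylic bromide proceeds by SN2 attack of phosphorus at CH2 and keeps the E alkene.

**Step 14**
Reactants: 22 enal; 24 diethyl geranylphosphonate
Product: 25 (2Z)-2-{(2R,3S,4S)-4-hydroxy-2-(3-hydroxypropyl)-3,4-dimethyl-3-[(3E,5E,7E)-4,8,12-trimethyltrideca-3,5,7,11-tetraen-1-yl]cyclohexylidene}propanenitrile
Conditions: 24 (3.5 equiv), n-BuLi (3.4 equiv), THF/DMPU, −78 °C; then 22, −78 → 0 °C
Reagents that add atoms: none
Why: Horner–Wadsworth–Emmons olefination of the unhindered enal with the lithiated allylic phosphonate (excess to cover the two hydroxyl protons) forms C16=C17 with E selectivity and completes the all-E triene, the shielded nitrile being left alone at low temperature.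

**Step 15**
Reactants: 25 triene nitrile
Product: 27 (2Z)-2-{(2R,3S,4S)-4-hydroxy-2-(3-hydroxypropyl)-3,4-dimethyl-3-[(3E,5E,7E)-4,8,12-trimethyltrideca-3,5,7,11-tetraen-1-yl]cyclohexylidene}propanal (CNP0237252.1), via aldimine 26 (not isolated)
Conditions: i-Bu2AlH (5 equiv), toluene, −78 → −40 °C; then aq. KNaC4H4O6 and pH 5 citrate buffer, 0 °C
Reagents that add atoms: water, O
Why: Partial reduction of the nitrile with the aluminium hydride stops at the N-aluminated aldimine, whose buffered hydrolysis should give the enal with the Z geometry retained, the alkenes being inert and the hydroxyls merely consuming hydride.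

**Compound list**
1 | nerol, (2Z)-3,7-dimethylocta-2,6-dien-1-ol | CC(C)=CCC/C(C)=C\CO | starting material
2 | nerylboronic acid, [(2Z)-3,7-dimethylocta-2,6-dien-1-yl]boronic acid | CC(C)=CCC/C(C)=C\CB(O)O | intermediate
3 | methyl levulinate (methyl 4-oxopentanoate) | COC(=O)CCC(C)=O | starting material
4 | methyl (4S,5S)-4-[(dihydroxyboranyl)oxy]-5-ethenyl-4,5,9-trimethyldec-8-enoate (boron-bound allylation product) | CC(C)=CCC[C@@](C)(C=C)[C@](C)(CCC(=O)OC)OB(O)O | intermediate (not isolated)
5 | (5S)-5-[(3S)-3,7-dimethylocta-1,6-dien-3-yl]-5-methyloxolan-2-one | CC(C)=CCC[C@@](C)(C=C)[C@]1(C)CCC(=O)O1 | intermediate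
6 | (5S)-5-[(3S)-5-(3,3-dimethyloxiran-2-yl)-3-methylpent-1-en-3-yl]-5-methyloxolan-2-one (epoxide epimers) | CC1(C)OC1CC[C@@](C)(C=C)[C@]2(C)CCC(=O)O2 | intermediate (not isolated)
7 | (4S)-4-methyl-4-[(2S)-2-methyl-5-oxooxolan-2-yl]hex-5-enal | O=CCC[C@@](C)(C=C)[C@]1(C)CCC(=O)O1 | intermediate
8 | (5S)-5-[(3S)-6,6-dimethoxy-3-methylhex-1-en-3-yl]-5-methyloxolan-2-one | COC(OC)CC[C@@](C)(C=C)[C@]1(C)CCC(=O)O1 | intermediate
9 | (5S,6S)-6-ethenyl-5-hydroxy-9,9-dimethoxy-5,6-dimethylnonan-2-one (in equilibrium with its cyclic hemiketal) | COC(OC)CC[C@@](C)(C=C)[C@@](C)(O)CCC(C)=O | intermediate (not isolated)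
10 | 4-[(2S,3S)-3-ethenyl-6-methoxy-2,3-dimethyloxan-2-yl]butan-2-one (anomeric mixture) | COC1CC[C@@](C)(C=C)[C@](C)(CCC(C)=O)O1 | intermediate
11 | triethyl({4-[(2S,3S)-3-ethenyl-6-methoxy-2,3-dimethyloxan-2-yl]but-1-en-2-yl}oxy)silane | COC1CC[C@@](C)(C=C)[C@](C)(CCC(=C)O[Si](CC)(CC)CC)O1 | intermediate
12 | triethyl{[(4aS,8aS)-2-methoxy-4a,8a-dimethyl-3,4,4a,7,8,8a-hexahydro-2H-chromen-6-yl]oxy}silane (trans-fused) | COC1CC[C@@]2(C)C=C(O[Si](CC)(CC)CC)CC[C@]2(C)O1 | intermediate
13 | allyl methyl carbonate | COC(=O)OCC=C | starting material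
14 | (4aS,8aS)-2-methoxy-4a,8a-dimethyl-5-(prop-2-en-1-yl)octahydro-6H-chromen-6-one, both C5 epimers (C5 = C2 of the plan) | COC1CC[C@@]2(C)C(CC=C)C(=O)CC[C@]2(C)O1 | intermediate (not isolated)
15 | (4aS,5S,8aS)-2-methoxy-4a,8a-dimethyl-5-(prop-2-en-1-yl)octahydro-6H-chromen-6-one (allyl equatorial) | COC1CC[C@@]2(C)[C@H](CC=C)C(=O)CC[C@]2(C)O1 | intermediate
16 | diethyl (1-cyanoethyl)phosphonate | CCOP(=O)(OCC)C(C)C#N | starting material
17 | (2Z)-2-[(4aS,5R,8aS)-2-methoxy-4a,8a-dimethyl-5-(prop-2-en-1-yl)octahydro-6H-chromen-6-ylidene]propanenitrile | COC1CC[C@@]2(C)[C@H](CC=C)/C(=C(/C)C#N)CC[C@]2(C)O1 | intermediate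
18 | (2Z)-2-{(4aS,5R,8aS)-5-[3-(9-borabicyclo[3.3.1]nonan-9-yl)propyl]-2-methoxy-4a,8a-dimethyloctahydro-6H-chromen-6-ylidene}propanenitrile | COC1CC[C@@]2(C)[C@H](CCCB3C4CCCC3CCC4)/C(=C(/C)C#N)CC[C@]2(C)O1 | intermediate (not isolated)
19 | (2Z)-2-[(4aS,5R,8aS)-5-(3-hydroxypropyl)-2-methoxy-4a,8a-dimethyloctahydro-6H-chromen-6-ylidene]propanenitrile | COC1CC[C@@]2(C)[C@H](CCCO)/C(=C(/C)C#N)CC[C@]2(C)O1 | intermediate
20 | (2Z)-2-[(4aS,5R,8aS)-2-hydroxy-5-(3-hydroxypropyl)-4a,8a-dimethyloctahydro-6H-chromen-6-ylidene]propanenitrile (lactol) | OC1CC[C@@]2(C)[C@H](CCCO)/C(=C(/C)C#N)CC[C@]2(C)O1 | intermediate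
21 | 2-(triphenyl-λ5-phosphanylidene)propanal | CC(C=O)=P(c1ccccc1)(c1ccccc1)c1ccccc1 | starting material
22 | (2Z)-2-{(2R,3S,4S)-4-hydroxy-2-(3-hydroxypropyl)-3,4-dimethyl-3-[(3E)-4-methyl-5-oxopent-3-en-1-yl]cyclohexylidene}propanenitrile | O=C/C(C)=C/CC[C@@]1(C)[C@H](CCCO)/C(=C(/C)C#N)CC[C@]1(C)O | intermediate
23 | geranyl bromide, (2E)-1-bromo-3,7-dimethylocta-2,6-diene | CC(C)=CCC/C(C)=C/CBr | starting material
24 | diethyl [(2E)-3,7-dimethylocta-2,6-dien-1-yl]phosphonate | CC(C)=CCC/C(C)=C/CP(=O)(OCC)OCC | intermediate
25 | (2Z)-2-{(2R,3S,4S)-4-hydroxy-2-(3-hydroxypropyl)-3,4-dimethyl-3-[(3E,5E,7E)-4,8,12-trimethyltrideca-3,5,7,11-tetraen-1-yl]cyclohexylidene}propanenitrile | CC(C)=CCC/C(C)=C/C=C/C(C)=C/CC[C@@]1(C)[C@H](CCCO)/C(=C(/C)C#N)CC[C@]1(C)O | intermediate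
26 | aldimine of 27 (aluminium-bound until work-up) | CC(C)=CCC/C(C)=C/C=C/C(C)=C/CC[C@@]1(C)[C@H](CCCO)/C(=C(/C)C=N)CC[C@]1(C)O | intermediate (not isolated)
27 | (2Z)-2-{(2R,3S,4S)-4-hydroxy-2-(3-hydroxypropyl)-3,4-dimethyl-3-[(3E,5E,7E)-4,8,12-trimethyltrideca-3,5,7,11-tetraen-1-yl]cyclohexylidene}propanal | CC(C)=CCC/C(C)=C/C=C/C(C)=C/CC[C@@]1(C)[C@H](CCCO)/C(=C(/C)C=O)CC[C@]1(C)O | target

**Step count and risks**
Total: 15 steps. Longest linear sequence: 14 steps (steps 1–12, 14 and 15, from nerol).

Steps most likely to fail: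

1. Step 7. The ruthenium alkylidene may initiate too slowly at the neopentyl-type vinyl group, so that catalyst decay and cleavage of the enol ether outrun ring closure. In that case the ring is closed on an all-carbon diene and the C2 enolate is generated afterwards from an enone. Setting out from lactone acetal 8, i-Bu2AlH at −78 °C gives the lactol F1. Wittig methylenation (Ph3P=CH2) opens it to the hydroxy diene F2, and PPTS closes the cyclic methyl acetal F3. The second-generation Grubbs catalyst, now initiating at the unhindered butenyl terminus, gives the cyclohexene F4. Hydroboration with 9-borabicyclo[3.3.1]nonane places boron at C3, remote from quaternary C1, to give the borane F5, which NaBO3·4H2O oxidises to the alcohol F6. Dess–Martin periodinane gives the ketone F7, and 2-iodoxybenzoic acid in DMSO dehydrogenates it to the enone F8 (C4=C5, the only side with a removable β-hydrogen). LiN(i-Pr)2 and allyl bromide then alkylate C2, the only enolisable position, to give the allyl enone F9. 1,4-Reduction with [(Ph3P)CuH]6 followed by NaOMe equilibration returns to the route at ketone 15.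

2. Step 9. The phosphonate anion may add incompletely to the shielded C3 carbonyl, or the two alkene geometries may be poorly discriminated. In that case the enal is made by allylic transposition and then converted into the nitrile. From ketone 15, CH2=C(CH3)MgBr with CeCl3 (THF, −78 °C) gives the tertiary isopropenyl carbinol F10. [C5H5NH][CrO3Cl] buffered with NaOAc effects the Babler–Dauben oxidative transposition to the enal F11, in which the formyl group rather than the methyl group should lie beside the equatorial C2 substituent; iodine-catalysed equilibration can enrich that isomer. NH2OH·HCl in pyridine gives the oxime F12, whose dehydration (1,1'-carbonyldiimidazole) rejoins the route at nitrile 17.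

3. Step 2. The diol-bound chair may distinguish the methyl group from the ester arm of this dialkyl ketone too weakly, eroding the diastereomer and enantiomer ratios. In that case stereochemical purity is restored by separating diastereomeric amides. From lactone 5 of insufficient purity, (S)-1-phenylethylamine and AlMe3 (toluene, 60 °C) open the ring to the hydroxy amide F13, which is separated from its diastereomers by chromatography or crystallisation. TsOH in toluene at 80 °C relactonises it and returns to the route at 5.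

**Further compounds**
F1 | step 7 | (5S)-5-[(3S)-6,6-dimethoxy-3-methylhex-1-en-3-yl]-5-methyloxolan-2-ol | COC(OC)CC[C@@](C)(C=C)[C@]1(C)CCC(O)O1
F2 | step 7 | (5S,6S)-6-ethenyl-9,9-dimethoxy-5,6-dimethylnon-1-en-5-ol | COC(OC)CC[C@@](C)(C=C)[C@@](C)(O)CCC=C
F3 | step 7 | (2S,3S)-2-(but-3-en-1-yl)-3-ethenyl-6-methoxy-2,3-dimethyloxane | COC1CC[C@@](C)(C=C)[C@](C)(CCC=C)O1
F4 | step 7 | (4aS,8aS)-2-methoxy-4a,8a-dimethyl-3,4,4a,7,8,8a-hexahydro-2H-chromene | COC1CC[C@@]2(C)C=CCC[C@]2(C)O1
F5 | step 7 | 9-[(4aS,8aS)-2-methoxy-4a,8a-dimethyloctahydro-2H-chromen-6-yl]-9-borabicyclo[3.3.1]nonane | COC1CC[C@@]2(C)CC(B3C4CCCC3CCC4)CC[C@]2(C)O1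
F6 | step 7 | (4aS,8aS)-2-methoxy-4a,8a-dimethyloctahydro-2H-chromen-6-ol | COC1CC[C@@]2(C)CC(O)CC[C@]2(C)O1
F7 | step 7 | (4aS,8aS)-2-methoxy-4a,8a-dimethyloctahydro-6H-chromen-6-one | COC1CC[C@@]2(C)CC(=O)CC[C@]2(C)O1
F8 | step 7 | (4aS,8aS)-2-methoxy-4a,8a-dimethyl-2,3,4,4a,5,8a-hexahydro-6H-chromen-6-one | COC1CC[C@@]2(C)CC(=O)C=C[C@]2(C)O1
F9 | step 7 | (4aS,5S,8aS)-2-methoxy-4a,8a-dimethyl-5-(prop-2-en-1-yl)-2,3,4,4a,5,8a-hexahydro-6H-chromen-6-one | COC1CC[C@@]2(C)[C@H](CC=C)C(=O)C=C[C@]2(C)O1
F10 | step 9 | (4aS,8aS)-2-methoxy-4a,8a-dimethyl-5-(prop-2-en-1-yl)-6-(prop-1-en-2-yl)octahydro-2H-chromen-6-ol (allyl as in 15, carbinol configuration open) | COC1CC[C@@]2(C)[C@H](CC=C)C(O)(C(C)=C)CC[C@]2(C)O1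
F11 | step 9 | (2Z)-2-[(4aS,5R,8aS)-2-methoxy-4a,8a-dimethyl-5-(prop-2-en-1-yl)octahydro-6H-chromen-6-ylidene]propanal | COC1CC[C@@]2(C)[C@H](CC=C)/C(=C(/C)C=O)CC[C@]2(C)O1
F12 | step 9 | oxime of F11 | COC1CC[C@@]2(C)[C@H](CC=C)/C(=C(/C)C=NO)CC[C@]2(C)O1
F13 | step 2 | (4S,5S)-5-ethenyl-4-hydroxy-4,5,9-trimethyl-N-[(1S)-1-phenylethyl]dec-8-enamide | C[C@H](NC(=O)CC[C@](C)(O)[C@](C)(C=C)CCC=C(C)C)c1ccccc1
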